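Target in beta, the flask to be acted on at 8.0 d, grows slowly: 11.8% at 1.67 d, 18.8% at 6.00 d. A slow rise invites waiting or heating. But the last two readings of beta differ by 0.4 percentage points against a scatter of 0.3 points, so beta may have stopped rather than be slow, and the next move hangs on which.

| setting | beta | epsilon | flask |
|---|---|---|---|
| substrate | 0.30 M | 0.45 M | 0.30 M |
| reagent | 0.285 M | 0.285 M | 0.285 M |
| temperature | 80 °C | 75 °C | 80 °C |
| remark | the very flask that is asked about, followed so far | run made earlier |  |
| time |  |  | 8.0 d |

| run | time / d | target / % | substrate / % |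
|---|---|---|---|
| beta | 1.67 | 11.8 | 23.8 |
| beta | 3.00 | 16.7 | 23.6 |
| beta | 5.00 | 18.4 | 23.6 |
| beta | 6.00 | 18.8 | 23.4 |
| epsilon | 1.04 | 1.9 | 44.1 |
| epsilon | 2.00 | 3.9 | 43.7 |
| epsilon | 5.00 | 6.7 | 43.8 |
| epsilon | 12.0 | 6.6 | 43.4 |

(each reading ± 0.3 percentage points)

- Sunday's: at 8.0 d add substrate, 50.0% of the amount charged, then wait 2.5 d
- Wednesday's: at 8.0 d add reagent, 50.0% of the amount charged, then wait 2.5 d
- Saturday's: change nothing and wait 2.5 d more
- Monday's: at 8.0 d raise the temperature by 10 K, then wait 2.5 d

- target, in percent of the substrate first charged, at 8.0 d
- what to do for the largest gain in target; "none" if nothing gains more than 2 percentage points (Sunday's / Wednesday's / Saturday's / Monday's / none)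
- target present, in percent of the substrate first charged, after Sunday's
- target present, in percent of the substrate first charged, after Saturday's

- what is added takes up no volume worth counting
- the numbers in the tables scatter by 0.3 percentage points (one standard deviation)
- a reading or a percentage of target counts all its forms, free or not

Dividing the rate of reagent use by the rates of substrate loss and target growth takes time out and leaves a count, which the plateaus can test without any rate constant. Let r be the reagent charge over the substrate charge, l the share of substrate lost and u the share of target. In beta, l + u is 95.4% against r of 95.0%. In epsilon, with another charge and temperature, it is 63.2% against 63.3%. So the reading is one reagent per substrate lost and one more per target, with reagent as the limiting reagent.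

Beta then stands at r − l = 18.4%, and this is the reagent ceiling, the target paid for by the reagent that remains once each lost substrate has taken its share. Waiting changes neither r nor, on the flat substrate readings of beta, l. Heating and Sunday's bring no reagent, so the reagent charge in r stays as it stands. Wednesday's raises r to 142%, and if the whole substrate charge is taken as lost the ceiling is estimated at 42.5%, a gain of 24 points, which exceeds the margin of 2 points. Beta read 16.7% at 3.00 d, short of its last reading, and Wednesday's has 2.5 d, less than that time, so this reckoning expects somewhat less than that gain. The next run therefore charges reagent.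

The forecast gives 19% (18.5% to 19.6%) at 8.0 d, 19.1% after Saturday's and 19% after Sunday's, and picks Wednesday's: “Fresh reagent is the only move likely to gain”.

The flask gives 18.8% at 8.0 d, 18.8% after Saturday's, 18.8% after Sunday's, and Wednesday's gains 22 points. At 8.00 d the flask holds 0% of its charged reagent free.

    substrate + reagent → intermediate A (k = 3.47 × 10⁻⁴ M⁻¹ s⁻¹, Ea = 61.0 kJ mol⁻¹)
    reagent + intermediate A → intermediate B (k = 1.07 × 10⁻⁴ M⁻¹ s⁻¹, Ea = 85.0 kJ mol⁻¹)
    substrate + reagent ⇌ intermediate C (K = 0.955 M⁻¹, k = 0.00109 M⁻¹ s⁻¹, Ea = 86.0 kJ mol⁻¹, ΔH = −3.00 kJ mol⁻¹)
    intermediate B → target (k = 9.93 × 10⁻⁶ s⁻¹, Ea = 120 kJ mol⁻¹)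
    reagent + target ⇌ idle adduct, settled at all times (K = 2.00 M⁻¹, ΔH = −32.0 kJ mol⁻¹)
    (constants at 80 °C)

With the 23.8% of substrate free in the flask at 8.00 d in place of the beta reading, r − l comes to 18.8%, beside the 18.8% of target. In the repeat at 65 °C, 21% of substrate stays free, so the ceiling is 15.8%, and that flask holds 9.81% of target and 5.95% of intermediate B, together 15.8%.

The runs are calculated for substances that don't exist, noise included.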